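**Strategy.** The route rests on disconnecting the octadecanoyl chain between its C7 and C8 methylene carbons. A room-temperature alkyl–alkyl Suzuki–Miyaura coupling joins an oxolan-3-yl 7-bromoheptanoate, whose C5 side chain is still a dimethyl acetal, with B-undecyl-9-BBN made in the flask from 1-undecene, and so completes the C18 ester in one operation. The step exploits that C7 and C8 are unfunctionalised primary sp3 carbons, separated by five methylenes from the ester carbonyl on O–C3 of the oxolane and remote from the ring stereocentres C2, C3 and C5. The terminal C=C and the C1′ carbinol are added only afterwards, so neither borane nor palladium meets a competing alkene or hydroxyl. The oxolane core comes from a chloroaldehyde aldol, syn reduction and chloride displacement.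

Key step: step 6

Remark: locants follow the oxolane (O1, C2 pentyl, C3 acyloxy, C5 side chain, C1′ the carbinol carbon); acyl carbons are counted from the carbonyl carbon (C1). All numbered starting materials are taken as commercially available. Chloroaldehyde 2 and aldehyde 15 are configurationally labile and are used crude at once.

**Step 1**
Reactants: 1 heptanal
Product: 2 (R)-2-chloroheptanal
Conditions: NCS (1.3 equiv), (2S,5S)-2,5-diphenylpyrrolidine (10 mol%), CH2Cl2, 0 °C to rt; pentane, filtration
Reagents that add atoms: N-chlorosuccinimide, O=C1CCC(=O)N1Cl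
Why: Enamine-catalysed electrophilic α-chlorination of an aldehyde, in which the C2-symmetric amine shields one face of the E-enamine so that chlorine should enter to give the (R)-chloride, the (2S,5S) catalyst being the mirror image of the one associated with (S)-products.

**Step 2**
Reactants: 2 (R)-2-chloroheptanal; 3 1,1-dimethoxypropan-2-one
Product: 5 (4S,5R)-5-chloro-4-hydroxy-1,1-dimethoxydecan-2-one, via lithium enolate 4 (not isolated)
Conditions: 3, LDA (1.15 equiv), THF, −78 °C; then 2, −78 °C; AcOH quench at −78 °C
Reagents that add atoms: none
Why: Aldol addition of the kinetic methyl-side lithium enolate to the α-chloroaldehyde, which by the Cornforth (polar Felkin–Anh) model should give the 1,2-anti chlorohydrin and so set C4 as S from the (R)-chloride.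

**Step 3**
Reactants: 5 (4S,5R)-5-chloro-4-hydroxy-1,1-dimethoxydecan-2-one
Product: 7 (2R,4S,5R)-5-chloro-1,1-dimethoxydecane-2,4-diol, via diethylboron chelate 6 (not isolated)
Conditions: Et2BOMe (1.1 equiv), THF/MeOH 4:1, −78 °C; NaBH4, −78 °C; AcOH, then repeated evaporation from MeOH
Reagents that add atoms: none
Why: Narasaka–Prasad reduction, in which external hydride attacks the six-membered boron chelate of the β-hydroxy ketone axially and should set C2 as R in a 1,3-syn relation to C4, with no base present that could close the chlorohydrin to an epoxide.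

**Step 4**
Reactants: 7 (2R,4S,5R)-5-chloro-1,1-dimethoxydecane-2,4-diol
Product: 8 (2S,3S,5R)-5-(dimethoxymethyl)-2-pentyloxolan-3-ol
Conditions: AgOTf (1.1 equiv), Ag2O (1.1 equiv), THF, rt to 50 °C, dark
Reagents that add atoms: none
Why: Silver(I)-assisted intramolecular SN2 etherification (5-exo-tet) in which the C2 hydroxyl displaces the C5 chloride with inversion, so the anti chlorohydrin should become the 2,3-cis oxolane and the syn diol the 2,5-trans ring, while Ag2O takes up the acid so that the acetal survives and no alkoxide is there to form an epoxide.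

**Step 5**
Reactants: 8 (2S,3S,5R)-5-(dimethoxymethyl)-2-pentyloxolan-3-ol; 9 7-bromoheptanoic acid
Product: 10 (2S,3S,5R)-5-(dimethoxymethyl)-2-pentyloxolan-3-yl 7-bromoheptanoate
Conditions: DIC (1.3 equiv), DMAP (0.1 equiv), CH2Cl2, 0 °C to rt
Reagents that add atoms: none
Why: Steglich esterification of the only free hydroxyl, the primary bromide being inert to the carbodiimide and to catalytic DMAP at this temperature.

**Step 6**
Reactants: 10 (2S,3S,5R)-5-(dimethoxymethyl)-2-pentyloxolan-3-yl 7-bromoheptanoate; 11 undec-1-ene; 12 9-borabicyclo[3.3.1]nonane (9-BBN)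
Product: 14 (2S,3S,5R)-5-(dimethoxymethyl)-2-pentyloxolan-3-yl octadecanoate, via B-undecyl-9-BBN 13 (not isolated)
Conditions: 11 (1.3 equiv), 12 (1.2 equiv), THF, 0 °C to rt; then 10, Pd(OAc)2 (4 mol%), PCy3 (8 mol%), K3PO4·H2O (1.2 equiv), THF, rt
Reagents that add atoms: none
Why: Anti-Markovnikov hydroboration of 11 gives the primary alkylborane 13; Pd(0)/PCy3 adds oxidatively to the primary C–Br bond of 10 (SN2-like), base-assisted transmetalation transfers the primary undecyl group from the borate, and reductive elimination forms the C7–C8 bond of the acyl chain. The closest known reaction type is the room-temperature alkyl–alkyl Suzuki–Miyaura coupling of unactivated primary alkyl bromides bearing β-hydrogens with B-alkyl-9-BBN reagents. No ring is closed and no stereocentre is formed or touched. The selectivity needed is C–C coupling ahead of β-hydride elimination and exclusive transfer of the primary alkyl group, secured by the bulky electron-rich PCy3 and by the slow transmetalation of the secondary bridgehead B–C bonds of the bicycle. The ester, the acetal and the oxolane stereocentres should survive the mild hydrated phosphate base at room temperature, and because the vinyl group and the C1′ hydroxyl are not yet present, neither the borane nor a palladium hydride can find an alkene.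

**Step 7**
Reactants: 14 (2S,3S,5R)-5-(dimethoxymethyl)-2-pentyloxolan-3-yl octadecanoate
Product: 15 (2S,3S,5R)-5-formyl-2-pentyloxolan-3-yl octadecanoate
Conditions: TFA/H2O 9:1, CH2Cl2, 0 °C; cold NaHCO3 work-up
Reagents that add atoms: water, O
Why: Acid-catalysed acetal hydrolysis via the oxocarbenium ion, to which the secondary ester is stable, and the short cold exposure should leave C5 unepimerised.

**Step 8**
Reactants: 15 (2S,3S,5R)-5-formyl-2-pentyloxolan-3-yl octadecanoate; 16 9-bromonon-1-ene
Product: 18 (2S,3S,5R)-5-[(1R)-1-hydroxydec-9-en-1-yl]-2-pentyloxolan-3-yl octadecanoate, via non-8-enylmagnesium bromide 17 (not isolated)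
Conditions: 16, Mg, Et2O, rt; 15, MgBr2·OEt2 (2 equiv), CH2Cl2, −78 °C, then the Grignard solution (1.3 equiv), −78 °C; 1 M HCl quench
Reagents that add atoms: none
Why: Cram-chelate-controlled Grignard addition, in which magnesium bridges the formyl oxygen and ring O1, the alkyl group should add to the carbonyl face on the side of the C5 hydrogen to give the threo (1′R) carbinol, and at −78 °C the chelated aldehyde should react far faster than the ester.

**Compound list**
1 | heptanal | CCCCCCC=O | starting material
2 | (R)-2-chloroheptanal | CCCCC[C@@H](Cl)C=O | intermediate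
3 | 1,1-dimethoxypropan-2-one | CC(=O)C(OC)OC | starting material
4 | lithium enolate of 3 (lithium 3,3-dimethoxyprop-1-en-2-olate) | [Li]OC(=C)C(OC)OC | intermediate (not isolated)
5 | (4S,5R)-5-chloro-4-hydroxy-1,1-dimethoxydecan-2-one | CCCCC[C@@H](Cl)[C@@H](O)CC(=O)C(OC)OC | intermediate
6 | diethylboron chelate of 5 (4-O-diethylboryl derivative) | CCCCC[C@@H](Cl)[C@@H](OB(CC)CC)CC(=O)C(OC)OC | intermediate (not isolated)
7 | (2R,4S,5R)-5-chloro-1,1-dimethoxydecane-2,4-diol | CCCCC[C@@H](Cl)[C@@H](O)C[C@@H](O)C(OC)OC | intermediate
8 | (2S,3S,5R)-5-(dimethoxymethyl)-2-pentyloxolan-3-ol | COC(OC)[C@H]1C[C@H](O)[C@H](CCCCC)O1 | intermediate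
9 | 7-bromoheptanoic acid | OC(=O)CCCCCCBr | starting material
10 | (2S,3S,5R)-5-(dimethoxymethyl)-2-pentyloxolan-3-yl 7-bromoheptanoate | COC(OC)[C@H]1C[C@H](OC(=O)CCCCCCBr)[C@H](CCCCC)O1 | intermediate
11 | undec-1-ene | C=CCCCCCCCCC | starting material
12 | 9-borabicyclo[3.3.1]nonane (9-BBN, used as its dimer or THF solution) | B1C2CCCC1CCC2 | starting material
13 | B-undecyl-9-borabicyclo[3.3.1]nonane | CCCCCCCCCCCB1C2CCCC1CCC2 | intermediate (not isolated)
14 | (2S,3S,5R)-5-(dimethoxymethyl)-2-pentyloxolan-3-yl octadecanoate | COC(OC)[C@H]1C[C@H](OC(=O)CCCCCCCCCCCCCCCCC)[C@H](CCCCC)O1 | intermediate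
15 | (2S,3S,5R)-5-formyl-2-pentyloxolan-3-yl octadecanoate | O=C[C@H]1C[C@H](OC(=O)CCCCCCCCCCCCCCCCC)[C@H](CCCCC)O1 | intermediate
16 | 9-bromonon-1-ene | C=CCCCCCCCBr | starting material
17 | non-8-enylmagnesium bromide | C=CCCCCCCC[Mg]Br | intermediate (not isolated)
18 | (2S,3S,5R)-5-[(1R)-1-hydroxydec-9-en-1-yl]-2-pentyloxolan-3-yl octadecanoate | C=CCCCCCCC[C@@H](O)[C@H]1C[C@H](OC(=O)CCCCCCCCCCCCCCCCC)[C@H](CCCCC)O1 | target

**Totals and risks**
Total step count: 8. Longest linear sequence: 8 steps (1 to 18).

Steps most likely to fail:

Step 8. The risk is poor facial selectivity at the formyl group if the magnesium chelate does not dominate, together with enolisation at C5 or competing attack at the ester. Fallback (substrate-controlled addition replaced by an oxidation–reduction correction): it sets out from 15. The Grignard addition is run without demand on selectivity and the crude carbinol mixture (18 with its C1′ epimer) is oxidised with Dess–Martin periodinane (CH2Cl2, NaHCO3, rt) to the ketone (2S,3S,5R)-5-(dec-9-enoyl)-2-pentyloxolan-3-yl octadecanoate F1. F1 is then reduced with L-Selectride (THF, −78 °C), where Felkin–Anh attack anti to ring O1 should give the threo carbinol and the ester is left alone. The fallback returns at 18.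

Step 6. The risk is β-hydride elimination or protodebromination of the alkylpalladium intermediate outrunning a slow transmetalation of the hindered borane. Fallback (cross-coupling replaced by olefin metathesis and hydrogenation, possible because no other alkene is present at this stage): it sets out from 8. Steglich esterification with oct-7-enoic acid (C=CCCCCCC(=O)O; DIC, DMAP, CH2Cl2) gives (2S,3S,5R)-5-(dimethoxymethyl)-2-pentyloxolan-3-yl oct-7-enoate F2. Cross-metathesis of F2 with excess dodec-1-ene (C=CCCCCCCCCCC; second-generation Grubbs catalyst, CH2Cl2, 40 °C) joins C7 to C8 as the alkene and gives (2S,3S,5R)-5-(dimethoxymethyl)-2-pentyloxolan-3-yl octadec-7-enoate F3 (E/Z mixture). Hydrogenation (H2, Pd/C, EtOAc) saturates it and returns at 14.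

Step 2. The risk is loss of configuration of the α-chloroaldehyde under the basic enolate and insufficient anti selectivity. Fallback (preformed enantioenriched electrophile replaced by an amine-catalysed aldol with dynamic kinetic resolution): it sets out from 1. NCS and D-proline (CH2Cl2, rt) give racemic 2-chloroheptanal F4 in the flask. Excess 3 and further D-proline are then added; proline racemises the chloroaldehyde continuously while the enamine of 3 should add to the matched (R)-enantiomer to give the (4S) anti chlorohydrin. The fallback returns at 5.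

**Further compounds**
F1 | step 8 | (2S,3S,5R)-5-(dec-9-enoyl)-2-pentyloxolan-3-yl octadecanoate | C=CCCCCCCCC(=O)[C@H]1C[C@H](OC(=O)CCCCCCCCCCCCCCCCC)[C@H](CCCCC)O1
F2 | step 6 | (2S,3S,5R)-5-(dimethoxymethyl)-2-pentyloxolan-3-yl oct-7-enoate | COC(OC)[C@H]1C[C@H](OC(=O)CCCCCC=C)[C@H](CCCCC)O1
F3 | step 6 | (2S,3S,5R)-5-(dimethoxymethyl)-2-pentyloxolan-3-yl octadec-7-enoate (E/Z mixture, E shown) | COC(OC)[C@H]1C[C@H](OC(=O)CCCCC/C=C/CCCCCCCCCC)[C@H](CCCCC)O1
F4 | step 2 | rac-2-chloroheptanal | CCCCCC(Cl)C=O
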